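**Retrosynthetic overview**
1. 18 ⇒ 17 ⇒ 16. The only stereocentre is set last, by asymmetric transfer hydrogenation of the ring-B aryl ketone, after BBr3 demethylation at the ketone stage.
2. 16 ⇒ 13. Ring B and the 18-membered macrocycle are disconnected together (retro-Diels–Alder across ring B) to an acyclic 2-aryloxybutadiene carrying a but-3-yn-2-ol terminus.
3. 13 ⇒ 10 + 12. This cuts the C–O bond between the ring-A phenol and a C4 diene unit (palladium catalysis, propargylic carbonate).
4. 10 ⇒ 7 (C1 Wittig homologation, ethynyl Grignard). 7 ⇒ 5 + 3 (B-alkyl Suzuki, A–CH2CH2–D). 3 ⇒ 1 + 2 (SNAr, C–O–D). 5 ⇒ 4 (Wittig).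
5. Ring order: rings A, C and D are bought. Ring B and the macrocycle form simultaneously in step 8, and no ring is made afterwards.

Assumption: CIP analysis of the given SMILES gives (S) at the benzylic carbinol carbon (OH > ring-B aryl > CH2Ar > H); ring A is the trioxygenated ring, ring B the para-phenylene, ring C the 1,2,3-trisubstituted ring and ring D the meta-phenylene; compounds 2 and 4 are taken as catalogue chemicals.

**Step 1**
Reactants: 1 3-bromophenol; 2 2-fluoro-3-methoxybenzaldehyde
Product: 3 2-(3-bromophenoxy)-3-methoxybenzaldehyde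
Conditions: K2CO3 (1.5 equiv), DMF, 120 °C, 12 h
Reagents that add atoms: none
Why: Nucleophilic aromatic substitution (SNAr), in which the ortho-formyl group activates the C–F bond towards the phenoxide while the unactivated C–Br bond is untouched.

**Step 2**
Reactants: 4 3-hydroxy-4,5-dimethoxybenzaldehyde
Product: 5 5-ethenyl-2,3-dimethoxyphenol
Conditions: MePPh3Br (2.2 equiv), KOtBu (3.2 equiv), THF, 0 °C → rt; aq. NH4Cl
Reagents that add atoms: methyltriphenylphosphonium bromide, C[P+](c1ccccc1)(c1ccccc1)c1ccccc1.[Br-]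
Why: Wittig methylenation, in which extra base carries the phenol as its phenoxide, which sits meta to the aldehyde and so does not deactivate it by conjugation.

**Step 3**
Reactants: 5 5-ethenyl-2,3-dimethoxyphenol; 3 2-(3-bromophenoxy)-3-methoxybenzaldehyde
Product: 7 2-{3-[2-(3-hydroxy-4,5-dimethoxyphenyl)ethyl]phenoxy}-3-methoxybenzaldehyde, via bis(9-BBN) adduct 6 (not isolated)
Conditions: 9-BBN-H (2.2 equiv), THF, 0 → 50 °C; then 3 M aq. K3PO4, then 3, Pd(dppf)Cl2 (5 mol %), DMF, 60 °C
Reagents that add atoms: none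
Why: Anti-Markovnikov hydroboration followed by B-alkyl Suzuki–Miyaura coupling, with the aqueous base added first so that it destroys residual B–H before aldehyde 3 enters and cleaves the aryl O–B bond.

**Step 4**
Reactants: 7 2-{3-[2-(3-hydroxy-4,5-dimethoxyphenyl)ethyl]phenoxy}-3-methoxybenzaldehyde
Product: 9 2-(2-{3-[2-(3-hydroxy-4,5-dimethoxyphenyl)ethyl]phenoxy}-3-methoxyphenyl)acetaldehyde, via methyl enol ether 8 (not isolated)
Conditions: MeOCH2PPh3Cl (2.5 equiv), KOtBu (3.5 equiv), THF, 0 °C → rt; then 2 M HCl, THF, 50 °C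
Reagents that add atoms: (methoxymethyl)triphenylphosphonium chloride, COC[P+](c1ccccc1)(c1ccccc1)c1ccccc1.[Cl-]; water, O
Why: Wittig one-carbon homologation through the methyl enol ether followed by acid hydrolysis, neither of which touches the diaryl ether, the aryl methyl ethers or the phenol.

**Step 5**
Reactants: 9 2-(2-{3-[2-(3-hydroxy-4,5-dimethoxyphenyl)ethyl]phenoxy}-3-methoxyphenyl)acetaldehyde
Product: 10 rac-1-(2-{3-[2-(3-hydroxy-4,5-dimethoxyphenyl)ethyl]phenoxy}-3-methoxyphenyl)but-3-yn-2-ol
Conditions: HC≡CMgBr (3 equiv), THF, −40 → 0 °C; aq. NH4Cl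
Reagents that add atoms: ethynylmagnesium bromide, C#C[Mg]Br
Why: Grignard 1,2-addition after sacrificial deprotonation of the phenol, where the weakly basic acetylide adds faster than it enolises the aldehyde and the new carbinol centre is deliberately racemic because step 8 oxidises it away.

**Step 6**
Reactants: 11 but-3-yn-2-ol (racemic)
Product: 12 but-3-yn-2-yl methyl carbonate (racemic)
Conditions: ClCO2Me (1.2 equiv), pyridine (1.5 equiv), CH2Cl2, 0 °C → rt
Reagents that add atoms: methyl chloroformate, COC(=O)Cl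
Why: Simple O-acylation of a secondary alcohol to the mixed carbonate, which installs the leaving group needed for ionisation by palladium.

**Step 7**
Reactants: 10 rac-1-(2-{3-[2-(3-hydroxy-4,5-dimethoxyphenyl)ethyl]phenoxy}-3-methoxyphenyl)but-3-yn-2-ol; 12 but-3-yn-2-yl methyl carbonate
Product: 13 rac-1-{2-[3-(2-{3-(buta-1,3-dien-2-yloxy)-4,5-dimethoxyphenyl}ethyl)phenoxy]-3-methoxyphenyl}but-3-yn-2-ol
Conditions: Pd2(dba)3 (2.5 mol %), dppf (6 mol %), 12 (2 equiv), 1,4-dioxane, 80 °C
Reagents that add atoms: none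
Why: Tsuji-type propargylic substitution, in which zerovalent palladium ionises and decarboxylates 12 to an η3-propargyl/allenyl complex, the phenol attacks its central carbon, and the resulting 2-aryloxy-π-allyl complex loses a β-hydride from the methyl group to release the 2-aryloxy-1,3-diene, while the unactivated carbinol and alkyne of 10 stay out of it.

**Step 8**
Reactants: 13 rac-1-{2-[3-(2-{3-(buta-1,3-dien-2-yloxy)-4,5-dimethoxyphenyl}ethyl)phenoxy]-3-methoxyphenyl}but-3-yn-2-ol
Product: 16 macrocyclic aryl benzyl ketone tri-O-methyl ether (rings A–O–B–CO–CH2–C–O–D–CH2CH2–A), via ynone 14 (not isolated), via cyclohexadiene macrocycle 15 (not isolated)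
Conditions: activated MnO2 (30 equiv), 4 Å MS, PhCl (final 1 mM; 13 added over 10 h), 130 °C, 36 h
Reagents that add atoms: none
Why: Proposed new method: MnO2 oxidises the propargylic alcohol to the terminal ynone at low stationary concentration, the nucleophilic CH2 terminus next to the aryloxy carbon of the diene bonds to the ynone β-carbon (para rule) in a macrocyclising type 2 intramolecular Diels–Alder reaction that closes the six-membered ring and the 18-membered ring together, and the same MnO2 dehydrogenates the 1-acyl-4-aryloxycyclohexa-1,4-diene to ring B, the closest known reaction types being MnO2 tandem oxidation processes, large-ring-forming intramolecular Diels–Alder reactions and Diels–Alder/aromatisation of 2-oxygenated dienes with ynones.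

**Step 9**
Reactants: 16 macrocyclic aryl benzyl ketone tri-O-methyl ether
Product: 17 macrocyclic triphenol ketone
Conditions: BBr3 (8 equiv), CH2Cl2, −78 °C → rt; H2O
Reagents that add atoms: none
Why: Lewis-acid cleavage of the three aryl methyl ethers, done at the ketone stage because diaryl ethers and the ketone tolerate BBr3 whereas the later para-aryloxybenzylic alcohol would ionise.

**Step 10**
Reactants: 17 macrocyclic triphenol ketone
Product: 18 target (S)-carbinol CNP0356934.1
Conditions: RuCl[(S,S)-TsDPEN](p-cymene) (2 mol %), HCO2H/Et3N (5:2), EtOAc, degassed, 40 °C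
Reagents that add atoms: none
Why: Noyori asymmetric transfer hydrogenation, in which the (S,S)-catalyst places ring B under its η6-arene (CH/π contact) and delivers hydride to the Re face as for acetophenone, giving the (S)-alcohol, while the phenols stay protonated in the mildly acidic medium.

**Compound list**
1 | 3-bromophenol | Oc1cccc(Br)c1 | starting material
2 | 2-fluoro-3-methoxybenzaldehyde | COc1cccc(C=O)c1F | starting material
3 | 2-(3-bromophenoxy)-3-methoxybenzaldehyde | COc1cccc(C=O)c1Oc1cccc(Br)c1 | intermediate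
4 | 3-hydroxy-4,5-dimethoxybenzaldehyde | COc1cc(C=O)cc(O)c1OC | starting material
5 | 5-ethenyl-2,3-dimethoxyphenol | COc1cc(C=C)cc(O)c1OC | intermediate
6 | O,C-bis(9-BBN) adduct of 5 (aryl borinate and primary B-alkyl borane) | COc1cc(CCB2C3CCCC2CCC3)cc(OB2C3CCCC2CCC3)c1OC | intermediate
7 | 2-{3-[2-(3-hydroxy-4,5-dimethoxyphenyl)ethyl]phenoxy}-3-methoxybenzaldehyde | COc1cccc(C=O)c1Oc1cccc(CCc2cc(O)c(OC)c(OC)c2)c1 | intermediate
8 | methyl enol ether of 9 (E/Z mixture) | COC=Cc1cccc(OC)c1Oc1cccc(CCc2cc(O)c(OC)c(OC)c2)c1 | intermediate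
9 | 2-(2-{3-[2-(3-hydroxy-4,5-dimethoxyphenyl)ethyl]phenoxy}-3-methoxyphenyl)acetaldehyde | O=CCc1cccc(OC)c1Oc1cccc(CCc2cc(O)c(OC)c(OC)c2)c1 | intermediate
10 | rac-1-(2-{3-[2-(3-hydroxy-4,5-dimethoxyphenyl)ethyl]phenoxy}-3-methoxyphenyl)but-3-yn-2-ol | C#CC(O)Cc1cccc(OC)c1Oc1cccc(CCc2cc(O)c(OC)c(OC)c2)c1 | intermediate
11 | but-3-yn-2-ol (racemic) | CC(O)C#C | starting material
12 | but-3-yn-2-yl methyl carbonate (racemic) | CC(OC(=O)OC)C#C | intermediate
13 | rac-dienyl ether carbinol (ring-A O-buta-1,3-dien-2-yl ether of 10) | C=CC(=C)Oc1cc(CCc2cccc(Oc3c(CC(O)C#C)cccc3OC)c2)cc(OC)c1OC | intermediate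
14 | dienyl ether ynone (but-3-yn-2-one from 13) | C=CC(=C)Oc1cc(CCc2cccc(Oc3c(CC(=O)C#C)cccc3OC)c2)cc(OC)c1OC | intermediate
15 | macrocyclic 1-acyl-4-aryloxycyclohexa-1,4-diene | COc1cc2cc(c1OC)OC1=CCC(=CC1)C(=O)Cc1cccc(OC)c1Oc1cccc(c1)CC2 | intermediate
16 | macrocyclic aryl benzyl ketone tri-O-methyl ether | COc1cc2cc(c1OC)Oc1ccc(cc1)C(=O)Cc1cccc(OC)c1Oc1cccc(c1)CC2 | intermediate
17 | macrocyclic triphenol ketone | Oc1cc2cc(c1O)Oc1ccc(cc1)C(=O)Cc1cccc(O)c1Oc1cccc(c1)CC2 | intermediate
18 | CNP0356934.1, (S)-benzylic carbinol | Oc1cc2cc(c1O)Oc1ccc(cc1)[C@@H](O)Cc1cccc(O)c1Oc1cccc(c1)CC2 | target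

**Total step count:** 10. **Longest linear sequence:** 8 (steps 1, 3, 4, 5, 7, 8, 9, 10).

**Steps most likely to fail**

Step 8. The macrocyclising cycloaddition may be too slow to outrun ynone decomposition or oligomerisation, or it may leak to the meta regioisomer.
- The fallback sets out from 9 and comes back at 16. Ring B is bought instead of built.
- 9 is treated with 4-fluorophenylmagnesium bromide (2.2 equiv, THF, −40 °C) to give the racemic 4-fluorophenyl carbinol F1.
- SO3·pyridine/DMSO/Et3N oxidises it to the 4-fluorophenyl benzyl ketone F2.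
- Cs2CO3 in DMF (2 mM, 90 °C) then closes the A–O–B diaryl ether by intramolecular SNAr para to the ketone, delivering 16.

Step 7. A second phenol may add to the π-allyl complex, or plain O-propargylation may occur instead of diene release.
- The fallback sets out from 10 and comes back at 16, bypassing 13 to 15. The open-chain diene is replaced by a 2-pyranone attached without any metal.
- 10 and 4-bromo-2H-pyran-2-one (K2CO3, MeCN, rt, vinylogous addition–elimination) give the 4-aryloxy-2-pyranone carbinol F3.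
- Dess–Martin periodinane gives the pyranone ynone F4.
- Heating at 1 mM in 1,2-dichlorobenzene (200 °C, sealed tube) gives the bridged bicyclic lactone F5. This extrudes CO2 and so forms ring B and the macrocycle as 16 without an oxidant. The cycloaddition is slower than with the open diene, but the pyranone ether tolerates the higher temperature.

Step 10. The catechol may bind ruthenium, or the aryl/benzyl discrimination in the macrocycle may give only moderate ee.
- The fallback sets out from 17 and comes back at 18.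
- TBSCl/imidazole (DMF, rt) gives the tris(TBS) ketone F6.
- (R)-2-methyl-CBS-oxazaborolidine (20 mol %) with BH3·SMe2 (THF, −20 °C) gives the (S)-carbinol tris(TBS) ether F7. Its ee can be raised by crystallisation or chromatography on a chiral phase.
- TBAF/AcOH (THF, 0 °C) releases 18 without touching the benzylic alcohol.

**Further compounds**
F1 | step 8 | rac-1-(4-fluorophenyl)-2-(2-{3-[2-(3-hydroxy-4,5-dimethoxyphenyl)ethyl]phenoxy}-3-methoxyphenyl)ethanol | OC(Cc1cccc(OC)c1Oc1cccc(CCc2cc(O)c(OC)c(OC)c2)c1)c1ccc(F)cc1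
F2 | step 8 | 1-(4-fluorophenyl)-2-(2-{3-[2-(3-hydroxy-4,5-dimethoxyphenyl)ethyl]phenoxy}-3-methoxyphenyl)ethanone | O=C(Cc1cccc(OC)c1Oc1cccc(CCc2cc(O)c(OC)c(OC)c2)c1)c1ccc(F)cc1
F3 | step 7 | rac-4-aryloxy-2H-pyran-2-one carbinol (ring-A O-(2-oxo-2H-pyran-4-yl) ether of 10) | O=c1cc(Oc2cc(CCc3cccc(Oc4c(CC(O)C#C)cccc4OC)c3)cc(OC)c2OC)cco1
F4 | step 7 | 4-aryloxy-2H-pyran-2-one ynone | O=c1cc(Oc2cc(CCc3cccc(Oc4c(CC(=O)C#C)cccc4OC)c3)cc(OC)c2OC)cco1
F5 | step 7 | macrocyclic 2-oxabicyclo[2.2.2]octa-5,7-dien-3-one cycloadduct (racemic) | COc1cc2cc(c1OC)OC1=CC3OC(=O)C1C=C3C(=O)Cc1cccc(OC)c1Oc1cccc(c1)CC2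
F6 | step 10 | tris(tert-butyldimethylsilyl) ether of ketone 17 | CC(C)(C)[Si](C)(C)Oc1cc2cc(c1O[Si](C)(C)C(C)(C)C)Oc1ccc(cc1)C(=O)Cc1cccc(O[Si](C)(C)C(C)(C)C)c1Oc1cccc(c1)CC2
F7 | step 10 | (S)-carbinol tris(tert-butyldimethylsilyl) ether | CC(C)(C)[Si](C)(C)Oc1cc2cc(c1O[Si](C)(C)C(C)(C)C)Oc1ccc(cc1)[C@@H](O)Cc1cccc(O[Si](C)(C)C(C)(C)C)c1Oc1cccc(c1)CC2
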